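**Plan**

1. Retrosynthesis: C-9a–O, C-5a–C-6 and C-7–Br are cut together (bromenium-induced bicyclization of an acyclic 2R,3Z,6Z bromohydrin triene). The chain is then cut at C-5–C-5a and C-2–C-3 in one linchpin operation, and last at C-9–C-9a (carbocupration).
2. Enabling feature: C-3 (vinylic, methyl-bearing), C-4 and C-5 (allylic CH2) of the oxepene form a Z-but-2-ene-1,3-diyl unit. It lies between C-5a, which is an sp2 carbon before the rings exist, and C-2, which can be brought in at the acyl oxidation level, so a Z-1-bromo-3-iodobut-2-ene linchpin can be closed at both ends by cross-coupling in one flask.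
3. Forward: a nine-carbon Z-alkenyl iodide from carbocupration of propyne; one-flask union of this unit, the four-carbon linchpin and a 1-ethoxyvinyl group (masked bromoacetyl helper); enol ether to bromomethyl ketone; ketone to carbinol; last, ring A (cyclohexane) and then ring B (oxepene) close in one cascade.
4. Stereochemistry: C-2 from CBS reduction. C-5a, C-7 and C-9a relative to one another come from chair-like anti addition across the Z alkene with equatorial bromine; the Z geometry, fixed by the syn carbocupration, gives the cis ring fusion. The absolute sense of ring A comes from a chiral bromenium carrier, and the enantiopure C-2 centre makes the wrong-face product a separable diastereomer.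

Key step: step 4

Remark: atoms are numbered as in the 1-benzoxepine name of the target (O-1, C-2 with CH2Br, C-3 with the methyl group, C-5a and C-9a at the ring fusion, C-7 with bromine); the chiral Lewis base is used as the enantiomer that gives the 7S centre; the named enantiomer of the CBS catalyst is assumed to give the 2R centre, and the antipodal catalyst would be taken if the sense proved opposite.

**Route**

Step 1
Reactants: 1 5-bromo-2-methylpent-2-ene; 2 propyne
Product: 6 (Z)-1-iodo-2,6-dimethylhepta-1,5-diene, via Grignard reagent 3 (not isolated), via alkylcopper 4 (not isolated), via alkenylcopper 5 (not isolated)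
Conditions: Mg, Et2O; CuBr·SMe2, Et2O/Me2S, −45 °C; propyne, −25 °C; I2, THF, −78 to 0 °C
Reagents that add atoms: iodine, II
Why: Carbocupration of a terminal alkyne by an alkylcopper–MgBr2 complex is a syn addition that puts the alkyl group on the internal carbon and copper on the terminal carbon cis to it, and iodinolysis of the C–Cu bond with retention should therefore give only the Z iodide, which fixes the geometry of the later C-5a=C-9a alkene.

Step 2
Reactants: 7 but-2-yn-1-ol
Product: 9 (Z)-3-iodobut-2-en-1-ol, via cyclic alkenylalanate 8 (not isolated)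
Conditions: NaAlH2(OCH2CH2OMe)2, THF, 0 °C to rt; I2, THF, −78 °C
Reagents that add atoms: iodine, II
Why: Alkoxide-directed trans-hydroalumination of the propargylic alcohol places aluminium on C-3 inside a five-membered alanate, and iodinolysis with retention should give the Z iodide (iodine cis to CH2OH) as the single isomer.

Step 3
Reactants: 9 (Z)-3-iodobut-2-en-1-ol
Product: 10 (Z)-1-bromo-3-iodobut-2-ene
Conditions: CBr4, PPh3, CH2Cl2, 0 °C
Reagents that add atoms: carbon tetrabromide, BrC(Br)(Br)Br
Why: Appel reaction, in which SN2 displacement of the alkoxyphosphonium ion by bromide under neutral conditions should convert the primary allylic alcohol without touching the vinylic iodide or the alkene geometry.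

Step 4
Reactants: 6 (Z)-1-iodo-2,6-dimethylhepta-1,5-diene; 10 (Z)-1-bromo-3-iodobut-2-ene; 11 tributyl(1-ethoxyvinyl)stannane
Product: 15 (3Z,6Z)-2-ethoxy-3,7,11-trimethyldodeca-1,3,6,10-tetraene, via alkenyllithium 12 (not isolated), via alkenylmagnesium bromide 13 (not isolated), via dienyl iodide 14 (not isolated)
Conditions: 6, t-BuLi (2 equiv), Et2O, −78 °C; MgBr2·OEt2, −78 to 0 °C; 10, Li2CuCl4 (3 mol %), THF, −40 to 0 °C; then 11, Pd(PPh3)4 (5 mol %), CuI (10 mol %), DMF, 50 °C, one flask
Reagents that add atoms: none
Why: Iodine–lithium exchange on 6 and transmetallation to magnesium give the configurationally stable alkenyl Grignard reagent 13, which a catalytic organocuprate formed from Li2CuCl4 couples with the allylic C–Br bond of 10 to make the C-5–C-5a bond; the vinylic iodide 14 left in the flask then undergoes Stille coupling with 11 (oxidative addition to Pd(PPh3)2, tin-to-palladium transmetallation assisted by CuI, reductive elimination) to make the C-2–C-3 bond. The closest known reaction types are the copper-catalysed head-to-tail coupling of Grignard reagents with geranyl- and neryl-type halides and the Stille coupling of alkenyl iodides with 1-alkoxyvinylstannanes. No ring is closed and no stereocentre is formed; the two Z alkenes are carried over from 6 and 10 because alkenyl–metal and alkenyl–palladium species keep their configuration and the allyl unit never becomes a freely rotating ion. The step needs chemoselectivity between the two carbon–halogen bonds of 10 and α selectivity at its allyl end: the cuprate attacks the sp3 C–Br bond far faster than the sp2 C–I bond, and γ attack would have to build a quaternary, iodine-bearing carbon, so C-5 should be substituted cleanly and the iodide saved for palladium. The 1-ethoxyvinyl group brings in C-2 and the CH2Br carbon at the acyl oxidation level and is converted in steps 5 and 6.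

Step 5
Reactants: 15 (3Z,6Z)-2-ethoxy-3,7,11-trimethyldodeca-1,3,6,10-tetraene
Product: 16 (3Z,6Z)-1-bromo-3,7,11-trimethyldodeca-3,6,10-trien-2-one
Conditions: NBS (1.0 equiv), NaHCO3, THF/H2O, −20 °C
Reagents that add atoms: N-bromosuccinimide, O=C1CCC(=O)N1Br; water, O
Why: The 2-ethoxy-1,3-diene is by far the most electron-rich alkene present, so NBS should brominate its terminal carbon and water should open the resulting oxocarbenium ion to a hemiketal that collapses to the bromomethyl ketone (the standard conversion of a 1-alkoxyvinyl group into a bromoacetyl group) before the three trisubstituted alkenes react.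

Step 6
Reactants: 16 (3Z,6Z)-1-bromo-3,7,11-trimethyldodeca-3,6,10-trien-2-one
Product: 17 (2R,3Z,6Z)-1-bromo-3,7,11-trimethyldodeca-3,6,10-trien-2-ol
Conditions: (R)-2-methyl-CBS-oxazaborolidine (20 mol %), catecholborane, toluene, −78 °C
Reagents that add atoms: none
Why: Corey–Bakshi–Shibata reduction, in which the ketone binds to the oxazaborolidine–borane complex with its larger, α-branched alkenyl group away from the catalyst and hydride is delivered to one face, which with the (R)-catalyst should set the 2R carbinol centre, while catecholborane at −78 °C should neither hydroborate the alkenes nor reduce the C–Br bond.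

Step 7
Reactants: 17 (2R,3Z,6Z)-1-bromo-3,7,11-trimethyldodeca-3,6,10-trien-2-ol
Product: 18 (2R,5aR,7S,9aS)-7-bromo-2-(bromomethyl)-3,6,6,9a-tetramethyl-2,5,5a,6,7,8,9,9a-octahydro-1-benzoxepine
Conditions: 1,3-dibromo-5,5-dimethylhydantoin (DBDMH, 1.1 equiv), chiral BINOL-derived thiophosphoramide Lewis base (10 mol %), toluene/CH2Cl2, −60 °C
Reagents that add atoms: 1,3-dibromo-5,5-dimethylhydantoin, CC1(C)N(Br)C(=O)N(Br)C1=O
Why: Bromenium-induced polyene cyclization, in which bromenium transfer to the terminal, most nucleophilic alkene starts a chair-like cascade where the Z alkene attacks C-6 through its C-5a end (6-endo closure of ring A) and the C-2 hydroxyl adds anti at C-9a (7-endo closure of ring B), so that bromine at C-7 is equatorial, the C-5 chain axial and the ether oxygen equatorial, which is the cis-fused 5aR,7S,9aS arrangement, the absolute sense being set by the chiral Lewis base and the diastereomer from attack on the other alkene face being removed by chromatography.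

**Compound list**

1 | 5-bromo-2-methylpent-2-ene | CC(C)=CCCBr | starting material
2 | propyne | CC#C | starting material
3 | (4-methylpent-3-en-1-yl)magnesium bromide | CC(C)=CCC[Mg]Br | intermediate
4 | (4-methylpent-3-en-1-yl)copper, as its MgBr2·SMe2 complex | CC(C)=CCC[Cu] | intermediate
5 | [(Z)-2,6-dimethylhepta-1,5-dien-1-yl]copper | [Cu]/C=C(/C)CCC=C(C)C | intermediate
6 | (Z)-1-iodo-2,6-dimethylhepta-1,5-diene | I/C=C(/C)CCC=C(C)C | intermediate
7 | but-2-yn-1-ol | CC#CCO | starting material
8 | sodium 2,2-bis(2-methoxyethoxy)-3-methyl-2,5-dihydro-1,2-oxaluminol-2-uide (cyclic alkenylalanate) | [Na+].COCCO[Al-]1(OCCOC)OCC=C1C | intermediate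
9 | (Z)-3-iodobut-2-en-1-ol | OC/C=C(\I)C | intermediate
10 | (Z)-1-bromo-3-iodobut-2-ene | BrC/C=C(\I)C | intermediate
11 | tributyl(1-ethoxyvinyl)stannane | CCCC[Sn](CCCC)(CCCC)C(=C)OCC | starting material
12 | [(Z)-2,6-dimethylhepta-1,5-dien-1-yl]lithium | [Li]/C=C(/C)CCC=C(C)C | intermediate
13 | [(Z)-2,6-dimethylhepta-1,5-dien-1-yl]magnesium bromide | Br[Mg]/C=C(/C)CCC=C(C)C | intermediate
14 | (2Z,5Z)-2-iodo-6,10-dimethylundeca-2,5,9-triene | C/C(I)=C/C/C=C(/C)CCC=C(C)C | intermediate
15 | (3Z,6Z)-2-ethoxy-3,7,11-trimethyldodeca-1,3,6,10-tetraene | C=C(OCC)/C(C)=C\C/C=C(/C)CCC=C(C)C | intermediate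
16 | (3Z,6Z)-1-bromo-3,7,11-trimethyldodeca-3,6,10-trien-2-one | BrCC(=O)/C(C)=C\C/C=C(/C)CCC=C(C)C | intermediate
17 | (2R,3Z,6Z)-1-bromo-3,7,11-trimethyldodeca-3,6,10-trien-2-ol | BrC[C@H](O)/C(C)=C\C/C=C(/C)CCC=C(C)C | intermediate
18 | (2R,5aR,7S,9aS)-7-bromo-2-(bromomethyl)-3,6,6,9a-tetramethyl-2,5,5a,6,7,8,9,9a-octahydro-1-benzoxepine | CC1=CC[C@@H]2C(C)(C)[C@@H](Br)CC[C@]2(C)O[C@H]1CBr | target

**Count and risks**

Total step count: 7. Longest linear sequence: 6 steps (from 7 to 18 through steps 2, 3, 4, 5, 6 and 7).

Steps most likely to fail:

1. Step 7. The chiral bromenium carrier may discriminate poorly between the faces of the remote terminal alkene, the internal alkenes may be brominated in competition, or the C-9a cation may lose a proton before the seven-membered ether closes. The fallback sets out from 17 and comes back at 18 and uses a softer, reversibly adding electrophile. Hg(OTf)2·PhNMe2 in MeNO2 at −20 °C should give, by the same chair-like anti addition, [(2R,5aR,7S,9aS)-2-(bromomethyl)-3,6,6,9a-tetramethyl-2,5,5a,6,7,8,9,9a-octahydro-1-benzoxepin-7-yl]mercury triflate F1. Aqueous KBr should convert it into bromo[(2R,5aR,7S,9aS)-2-(bromomethyl)-3,6,6,9a-tetramethyl-2,5,5a,6,7,8,9,9a-octahydro-1-benzoxepin-7-yl]mercury F2, and the isomer from attack on the other alkene face is separated at this stage by chromatography. Brominolysis of the C–Hg bond with retention (Br2, LiBr, pyridine, 0 °C, in the dark) should then give 18.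

2. Step 4. The two stages may not tolerate each other in one flask: the cuprate may also touch the vinylic iodide, and the magnesium halides may slow the palladium cycle so that protodestannylation or hydrolysis of the enol ether takes over. The fallback sets out from 6 and 10 and comes back at 16. The copper-catalysed coupling is run alone and 14 is isolated. Iodine–lithium exchange (t-BuLi, Et2O, −78 °C) should give [(2E,5Z)-6,10-dimethylundeca-2,5,9-trien-2-yl]lithium F3, which is acylated with 2-bromo-N-methoxy-N-methylacetamide at −78 °C to give 16 directly, so that tin, palladium and step 5 are avoided.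

3. Step 6. Enantioface discrimination may be poor because the bromomethyl group and the Z-alkenyl group differ too little in effective size, and conjugate reduction may compete. The fallback sets out from 16 and comes back at 17. Luche reduction (NaBH4, CeCl3·7H2O, MeOH, −40 °C) should give rac-(3Z,6Z)-1-bromo-3,7,11-trimethyldodeca-3,6,10-trien-2-ol F4. Kinetic resolution with immobilised Candida antarctica lipase B and vinyl acetate in hexane should acylate the 2S enantiomer to (2S,3Z,6Z)-1-bromo-3,7,11-trimethyldodeca-3,6,10-trien-2-yl acetate F5 and leave 17, which is separated by chromatography.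

**Further compounds**

F1 | step 7 | [(2R,5aR,7S,9aS)-2-(bromomethyl)-3,6,6,9a-tetramethyl-2,5,5a,6,7,8,9,9a-octahydro-1-benzoxepin-7-yl]mercury triflate | CC1=CC[C@@H]2C(C)(C)[C@@H]([Hg]OS(=O)(=O)C(F)(F)F)CC[C@]2(C)O[C@H]1CBr
F2 | step 7 | bromo[(2R,5aR,7S,9aS)-2-(bromomethyl)-3,6,6,9a-tetramethyl-2,5,5a,6,7,8,9,9a-octahydro-1-benzoxepin-7-yl]mercury | CC1=CC[C@@H]2C(C)(C)[C@@H]([Hg]Br)CC[C@]2(C)O[C@H]1CBr
F3 | step 4 | [(2E,5Z)-6,10-dimethylundeca-2,5,9-trien-2-yl]lithium | C/C([Li])=C/C/C=C(/C)CCC=C(C)C
F4 | step 6 | rac-(3Z,6Z)-1-bromo-3,7,11-trimethyldodeca-3,6,10-trien-2-ol | BrCC(O)/C(C)=C\C/C=C(/C)CCC=C(C)C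
F5 | step 6 | (2S,3Z,6Z)-1-bromo-3,7,11-trimethyldodeca-3,6,10-trien-2-yl acetate | BrC[C@@H](OC(C)=O)/C(C)=C\C/C=C(/C)CCC=C(C)C
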